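**Retrosynthetic overview**

1. Feature: ring carbon C1 (ring: C1 alkenyl, C3 OH, C4 CH3, C6 O-isobutyryl) carries the side-chain carbon Cα, whose two neighbours (=CH2 and CH2–O2CPh) are the two ends of a symmetric 2-arylallyl unit. That unit is stored as a cyclopropanol built on Cα.
2. Late disconnections: C3 O–H from O–benzyl (last step); C6 O–isobutyryl from O–CH2OCH3; CH2–O2CPh from CH2–Br; the allyl bromide from a 1-arylcyclopropyl mesylate by ring opening.
3. Key disconnection: both Cα–CH2 bonds of the cyclopropanol, back to the ester carbon of a methyl benzoate and the two carbons of one ethyl group of ethylmagnesium bromide (Kulinkovich reaction).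
4. The benzoate comes from 4-methylsalicylic acid: para-hydroxylation (Elbs), esterification, benzylation of the free 5-OH, acetal on the chelated 2-OH.
5. Ring order: the benzene ring is bought; the cyclopropane is the only ring made (step 5) and is opened again in step 7.

Key step: step 5

Remark: the target has no stereocentre and no alkene geometry, so the route needs only regiocontrol and chemoselectivity.

**Route**

Step 1
Reactants: 1 4-methylsalicylic acid (2-hydroxy-4-methylbenzoic acid)
Product: 3 2,5-dihydroxy-4-methylbenzoic acid, via aryl hydrogen sulfate 2 (not isolated)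
Conditions: K2S2O8, aq. NaOH, 0 °C → rt; then aq. HCl, 90 °C
Reagents that add atoms: potassium peroxodisulfate, [K+].[K+].[O-]S(=O)(=O)OOS(=O)(=O)[O-]
Why: Elbs persulfate oxidation: the phenoxide of 1 should attack a peroxide oxygen of peroxodisulfate through C5, the free position para to the phenol oxygen, and hot acid then hydrolyses the aryl sulfate 2 to the hydroquinone acid.

Step 2
Reactants: 3 2,5-dihydroxy-4-methylbenzoic acid
Product: 4 methyl 2,5-dihydroxy-4-methylbenzoate
Conditions: MeOH, H2SO4 (cat.), reflux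
Reagents that add atoms: methanol, CO
Why: Fischer esterification esterifies only the carboxylic acid, and the acidic medium protects the hydroquinone from air oxidation.

Step 3
Reactants: 4 methyl 2,5-dihydroxy-4-methylbenzoate
Product: 5 methyl 5-(benzyloxy)-2-hydroxy-4-methylbenzoate
Conditions: BnBr (1.05 equiv), K2CO3 (1.1 equiv), acetone, reflux, under N2
Reagents that add atoms: benzyl bromide, BrCc1ccccc1
Why: Williamson ether synthesis with one equivalent of base and halide should alkylate the free 5-OH, because the 2-OH is held in a hydrogen-bonded chelate with the ester carbonyl and is the poorer nucleophile.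

Step 4
Reactants: 5 methyl 5-(benzyloxy)-2-hydroxy-4-methylbenzoate
Product: 6 methyl 5-(benzyloxy)-2-(methoxymethoxy)-4-methylbenzoate
Conditions: NaH, DMF, 0 °C; then MeOCH2Cl, 0 °C → rt
Reagents that add atoms: chloromethyl methyl ether, COCCl
Why: Irreversible deprotonation breaks the chelate, and Williamson-type O-alkylation of the sodium phenoxide by the reactive chloromethyl ether gives the acetal.

Step 5
Reactants: 6 methyl 5-(benzyloxy)-2-(methoxymethoxy)-4-methylbenzoate; 7 ethylmagnesium bromide
Product: 8 1-[5-(benzyloxy)-2-(methoxymethoxy)-4-methylphenyl]cyclopropan-1-ol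
Conditions: EtMgBr (2.4 equiv, slow addition), Ti(OiPr)4 (0.2 equiv), THF, 0 °C → rt; sat. aq. NH4Cl
Reagents that add atoms: none
Why: Kulinkovich cyclopropanation, the closest precedent being the conversion of methyl benzoates into 1-arylcyclopropanols: two EtMgBr exchange onto Ti(OiPr)4 (tetravalent titanium) to give Et2Ti(OiPr)2, which loses ethane by β-hydride abstraction and forms a titanacyclopropane that behaves as a 1,2-dicarbanion. The ester carbonyl of 6 inserts into one Ti–C bond to give an oxatitanacyclopentane, methoxide is expelled to leave a β-titanio ketone, and the second Ti–C bond adds to that ketone carbon, so both Cα–CH2 bonds come from one ethyl unit. The cyclopropane ring closes in a 3-exo-trig mode, and further EtMgBr exchanges the titanium cyclopropanolate and renews the dialkyltitanium, so the metal is catalytic. No stereocentre arises, because Cα carries two equivalent CH2 groups. The step needs chemoselectivity for the ester over the benzyl ether and the acetal, and it must outrun plain 1,2-addition of EtMgBr to the ester; both phenols are capped, so no acidic proton consumes the reagent, and slow addition of the Grignard reagent to ester plus titanium keeps its standing concentration low.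

Step 6
Reactants: 8 1-[5-(benzyloxy)-2-(methoxymethoxy)-4-methylphenyl]cyclopropan-1-ol
Product: 9 1-[5-(benzyloxy)-2-(methoxymethoxy)-4-methylphenyl]cyclopropyl methanesulfonate
Conditions: MsCl, Et3N, CH2Cl2, −10 → 0 °C; used crude
Reagents that add atoms: methanesulfonyl chloride, CS(=O)(=O)Cl
Why: Sulfonylation through the sulfene should mesylate even this tertiary alcohol, and the strain of a cyclopropyl cation keeps the mesylate from ionising under these cold basic conditions.

Step 7
Reactants: 9 1-[5-(benzyloxy)-2-(methoxymethoxy)-4-methylphenyl]cyclopropyl methanesulfonate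
Product: 10 1-(benzyloxy)-5-(3-bromoprop-1-en-2-yl)-4-(methoxymethoxy)-2-methylbenzene
Conditions: MgBr2·OEt2 (3 equiv), Et2O, reflux
Reagents that add atoms: magnesium bromide (used as its diethyl etherate), Br[Mg]Br
Why: Cyclopropyl-to-allyl rearrangement: magnesium-assisted loss of mesylate is coupled to disrotatory electrocyclic opening to the symmetric 2-arylallyl cation, which bromide captures at either CH2 to give one product, and any ring-retained cyclopropyl bromide should re-ionise and drain to the more stable allyl bromide.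

Step 8
Reactants: 10 1-(benzyloxy)-5-(3-bromoprop-1-en-2-yl)-4-(methoxymethoxy)-2-methylbenzene; 11 benzoic acid
Product: 13 2-[5-(benzyloxy)-2-(methoxymethoxy)-4-methylphenyl]prop-2-en-1-yl benzoate, via cesium benzoate 12 (not isolated)
Conditions: PhCO2H, Cs2CO3, DMF, rt
Reagents that add atoms: none
Why: SN2 alkylation of the weakly ion-paired cesium carboxylate by a primary allylic bromide is fast in DMF, and direct and allylically transposed attack give the same product because the allyl unit is symmetric.

Step 9
Reactants: 13 2-[5-(benzyloxy)-2-(methoxymethoxy)-4-methylphenyl]prop-2-en-1-yl benzoate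
Product: 14 2-[5-(benzyloxy)-2-hydroxy-4-methylphenyl]prop-2-en-1-yl benzoate
Conditions: NaHSO4·SiO2, CH2Cl2, rt
Reagents that add atoms: none
Why: Acid-catalysed acetal cleavage on a mild heterogeneous acid should remove the phenolic methoxymethyl group without touching the benzyl ether, the benzoate or the 1,1-disubstituted alkene.

Step 10
Reactants: 14 2-[5-(benzyloxy)-2-hydroxy-4-methylphenyl]prop-2-en-1-yl benzoate; 15 isobutyryl chloride (2-methylpropanoyl chloride)
Product: 16 2-[5-(benzyloxy)-4-methyl-2-(2-methylpropanoyloxy)phenyl]prop-2-en-1-yl benzoate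
Conditions: iPrCOCl, Et3N, 4-(dimethylamino)pyridine (cat.), CH2Cl2, 0 °C
Reagents that add atoms: none
Why: Nucleophile-catalysed O-acylation of the phenol by the acid chloride should be much faster than attack of the phenoxide on the neighbouring allylic benzoate, whether at the allylic carbon or at the carbonyl.

Step 11
Reactants: 16 2-[5-(benzyloxy)-4-methyl-2-(2-methylpropanoyloxy)phenyl]prop-2-en-1-yl benzoate
Product: 17 2-[5-hydroxy-4-methyl-2-(2-methylpropanoyloxy)phenyl]prop-2-en-1-yl benzoate (target, CNP0245407.0)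
Conditions: BCl3, C6HMe5, CH2Cl2, −78 °C; then CHCl3/MeOH
Reagents that add atoms: none
Why: Lewis-acid cleavage of the aryl benzyl ether at low temperature, with pentamethylbenzene taking the benzyl cation by Friedel–Crafts alkylation, should leave both esters and the alkene intact and prevent benzylation of the electron-rich ring.

**Compound list**

1 | 4-methylsalicylic acid (2-hydroxy-4-methylbenzoic acid) | Cc1ccc(C(=O)O)c(O)c1 | starting material
2 | 2-hydroxy-4-methyl-5-(sulfooxy)benzoic acid (aryl hydrogen sulfate, present as its salt) | Cc1cc(O)c(C(=O)O)cc1OS(=O)(=O)O | intermediate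
3 | 2,5-dihydroxy-4-methylbenzoic acid | Cc1cc(O)c(C(=O)O)cc1O | intermediate
4 | methyl 2,5-dihydroxy-4-methylbenzoate | COC(=O)c1cc(O)c(C)cc1O | intermediate
5 | methyl 5-(benzyloxy)-2-hydroxy-4-methylbenzoate | COC(=O)c1cc(OCc2ccccc2)c(C)cc1O | intermediate
6 | methyl 5-(benzyloxy)-2-(methoxymethoxy)-4-methylbenzoate | COCOc1cc(C)c(OCc2ccccc2)cc1C(=O)OC | intermediate
7 | ethylmagnesium bromide | CC[Mg]Br | starting material
8 | 1-[5-(benzyloxy)-2-(methoxymethoxy)-4-methylphenyl]cyclopropan-1-ol | COCOc1cc(C)c(OCc2ccccc2)cc1C1(O)CC1 | intermediate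
9 | 1-[5-(benzyloxy)-2-(methoxymethoxy)-4-methylphenyl]cyclopropyl methanesulfonate | COCOc1cc(C)c(OCc2ccccc2)cc1C1(OS(C)(=O)=O)CC1 | intermediate
10 | 1-(benzyloxy)-5-(3-bromoprop-1-en-2-yl)-4-(methoxymethoxy)-2-methylbenzene | COCOc1cc(C)c(OCc2ccccc2)cc1C(=C)CBr | intermediate
11 | benzoic acid | OC(=O)c1ccccc1 | starting material
12 | cesium benzoate | [Cs+].[O-]C(=O)c1ccccc1 | intermediate
13 | 2-[5-(benzyloxy)-2-(methoxymethoxy)-4-methylphenyl]prop-2-en-1-yl benzoate | COCOc1cc(C)c(OCc2ccccc2)cc1C(=C)COC(=O)c1ccccc1 | intermediate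
14 | 2-[5-(benzyloxy)-2-hydroxy-4-methylphenyl]prop-2-en-1-yl benzoate | C=C(COC(=O)c1ccccc1)c1cc(OCc2ccccc2)c(C)cc1O | intermediate
15 | isobutyryl chloride (2-methylpropanoyl chloride) | CC(C)C(Cl)=O | starting material
16 | 2-[5-(benzyloxy)-4-methyl-2-(2-methylpropanoyloxy)phenyl]prop-2-en-1-yl benzoate | C=C(COC(=O)c1ccccc1)c1cc(OCc2ccccc2)c(C)cc1OC(=O)C(C)C | intermediate
17 | 2-[5-hydroxy-4-methyl-2-(2-methylpropanoyloxy)phenyl]prop-2-en-1-yl benzoate | C=C(COC(=O)c1ccccc1)c1cc(O)c(C)cc1OC(=O)C(C)C | target

**Step count**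

Total steps: 11. Longest linear sequence: 11 steps (1 to 17).

**Steps most likely to fail**

Step 7. The ionisation may stop at a ring-retained cyclopropyl bromide, because the ortho-alkoxy, para-methyl aryl group stabilises the closed cation. The Lewis acid may also strip the methoxymethyl acetal, after which the freed phenoxide would close onto the allylic bromide. The fallback avoids both the cation and the Lewis acid; it sets out from ester 6 and comes back at allyl bromide 10. Double addition of Me3SiCH2MgCl in the presence of anhydrous CeCl3 (THF, −78 °C → rt) to 6 should give 2-[5-(benzyloxy)-2-(methoxymethoxy)-4-methylphenyl]-1,3-bis(trimethylsilyl)propan-2-ol F1. Peterson elimination of this carbinol on silica gel in CH2Cl2 should give the allylsilane {2-[5-(benzyloxy)-2-(methoxymethoxy)-4-methylphenyl]prop-2-en-1-yl}(trimethyl)silane F2. Bromodesilylation with N-bromosuccinimide (propylene oxide, CH2Cl2, −78 °C) then attacks the terminal alkene carbon and expels silicon from the β-silyl cation. The low temperature favours the allylsilane over the aromatic ring, and the product is 10.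

Step 5. Plain double addition of EtMgBr to the ester may compete, and chelation of titanium by the ortho acetal oxygen may stall turnover on this hindered benzoate. The fallback builds the same cyclopropanol by carbene transfer; it sets out from ester 6 and comes back at cyclopropanol 8. Aminolysis with MeNH(OMe)·HCl and iPrMgCl (THF, −20 °C) should give 5-(benzyloxy)-N-methoxy-2-(methoxymethoxy)-N,4-dimethylbenzamide F3. MeMgBr (THF, 0 °C) then gives the methyl ketone 1-[5-(benzyloxy)-2-(methoxymethoxy)-4-methylphenyl]ethan-1-one F4. Enolisation with LiN(iPr)2 and trapping with Me3SiCl (THF, −78 °C) gives the silyl enol ether ({1-[5-(benzyloxy)-2-(methoxymethoxy)-4-methylphenyl]ethenyl}oxy)(trimethyl)silane F5. Simmons–Smith cyclopropanation (Et2Zn, CH2I2, CH2Cl2, 0 °C) gives the silyloxycyclopropane ({1-[5-(benzyloxy)-2-(methoxymethoxy)-4-methylphenyl]cyclopropyl}oxy)(trimethyl)silane F6. Methanolysis (K2CO3, MeOH, 0 °C) releases 8.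

Step 11. BCl3 or the HCl it liberates may ionise the allylic benzoate, add to the styrene-type alkene or cleave the phenolic isobutyrate. The fallback replaces the benzyl ether by a silyl ether that is removed by fluoride; it sets out from dihydroxy ester 4 and comes back at target 17. Silylation of the non-chelated 5-OH (iPr3SiCl, imidazole, DMF, rt) should give methyl 2-hydroxy-4-methyl-5-[tri(propan-2-yl)silyloxy]benzoate F7. The conditions of steps 4 to 10 are then repeated on the silyl series. This gives in turn:
- the acetal methyl 2-(methoxymethoxy)-4-methyl-5-[tri(propan-2-yl)silyloxy]benzoate F8;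
- the cyclopropanol 1-{2-(methoxymethoxy)-4-methyl-5-[tri(propan-2-yl)silyloxy]phenyl}cyclopropan-1-ol F9;
- its methanesulfonate 1-{2-(methoxymethoxy)-4-methyl-5-[tri(propan-2-yl)silyloxy]phenyl}cyclopropyl methanesulfonate F10;
- the allyl bromide [5-(3-bromoprop-1-en-2-yl)-4-(methoxymethoxy)-2-methylphenoxy]tri(propan-2-yl)silane F11;
- the allyl benzoate 2-{2-(methoxymethoxy)-4-methyl-5-[tri(propan-2-yl)silyloxy]phenyl}prop-2-en-1-yl benzoate F12;
- the phenol 2-{2-hydroxy-4-methyl-5-[tri(propan-2-yl)silyloxy]phenyl}prop-2-en-1-yl benzoate F13;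
- the isobutyrate 2-{4-methyl-2-(2-methylpropanoyloxy)-5-[tri(propan-2-yl)silyloxy]phenyl}prop-2-en-1-yl benzoate F14.

Buffered desilylation (HF·pyridine, THF/pyridine, 0 °C) should then give 17 without a Lewis acid.

**Further compounds**

F1 | step 7 | 2-[5-(benzyloxy)-2-(methoxymethoxy)-4-methylphenyl]-1,3-bis(trimethylsilyl)propan-2-ol | COCOc1cc(C)c(OCc2ccccc2)cc1C(O)(C[Si](C)(C)C)C[Si](C)(C)C
F2 | step 7 | {2-[5-(benzyloxy)-2-(methoxymethoxy)-4-methylphenyl]prop-2-en-1-yl}(trimethyl)silane | COCOc1cc(C)c(OCc2ccccc2)cc1C(=C)C[Si](C)(C)C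
F3 | step 5 | 5-(benzyloxy)-N-methoxy-2-(methoxymethoxy)-N,4-dimethylbenzamide | COCOc1cc(C)c(OCc2ccccc2)cc1C(=O)N(C)OC
F4 | step 5 | 1-[5-(benzyloxy)-2-(methoxymethoxy)-4-methylphenyl]ethan-1-one | COCOc1cc(C)c(OCc2ccccc2)cc1C(C)=O
F5 | step 5 | ({1-[5-(benzyloxy)-2-(methoxymethoxy)-4-methylphenyl]ethenyl}oxy)(trimethyl)silane | COCOc1cc(C)c(OCc2ccccc2)cc1C(=C)O[Si](C)(C)C
F6 | step 5 | ({1-[5-(benzyloxy)-2-(methoxymethoxy)-4-methylphenyl]cyclopropyl}oxy)(trimethyl)silane | COCOc1cc(C)c(OCc2ccccc2)cc1C1(O[Si](C)(C)C)CC1
F7 | step 11 | methyl 2-hydroxy-4-methyl-5-[tri(propan-2-yl)silyloxy]benzoate | COC(=O)c1cc(O[Si](C(C)C)(C(C)C)C(C)C)c(C)cc1O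
F8 | step 11 | methyl 2-(methoxymethoxy)-4-methyl-5-[tri(propan-2-yl)silyloxy]benzoate | COCOc1cc(C)c(O[Si](C(C)C)(C(C)C)C(C)C)cc1C(=O)OC
F9 | step 11 | 1-{2-(methoxymethoxy)-4-methyl-5-[tri(propan-2-yl)silyloxy]phenyl}cyclopropan-1-ol | COCOc1cc(C)c(O[Si](C(C)C)(C(C)C)C(C)C)cc1C1(O)CC1
F10 | step 11 | 1-{2-(methoxymethoxy)-4-methyl-5-[tri(propan-2-yl)silyloxy]phenyl}cyclopropyl methanesulfonate | COCOc1cc(C)c(O[Si](C(C)C)(C(C)C)C(C)C)cc1C1(OS(C)(=O)=O)CC1
F11 | step 11 | [5-(3-bromoprop-1-en-2-yl)-4-(methoxymethoxy)-2-methylphenoxy]tri(propan-2-yl)silane | COCOc1cc(C)c(O[Si](C(C)C)(C(C)C)C(C)C)cc1C(=C)CBr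
F12 | step 11 | 2-{2-(methoxymethoxy)-4-methyl-5-[tri(propan-2-yl)silyloxy]phenyl}prop-2-en-1-yl benzoate | COCOc1cc(C)c(O[Si](C(C)C)(C(C)C)C(C)C)cc1C(=C)COC(=O)c1ccccc1
F13 | step 11 | 2-{2-hydroxy-4-methyl-5-[tri(propan-2-yl)silyloxy]phenyl}prop-2-en-1-yl benzoate | C=C(COC(=O)c1ccccc1)c1cc(O[Si](C(C)C)(C(C)C)C(C)C)c(C)cc1O
F14 | step 11 | 2-{4-methyl-2-(2-methylpropanoyloxy)-5-[tri(propan-2-yl)silyloxy]phenyl}prop-2-en-1-yl benzoate | C=C(COC(=O)c1ccccc1)c1cc(O[Si](C(C)C)(C(C)C)C(C)C)c(C)cc1OC(=O)C(C)C
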